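The easy step comes first: follow one molecule of electrophile and ask whether it has reacted yet. With nucleophile in excess we treat the loss as pseudo-first-order, so we take its chance of still being there as exp(−X), where X counts the time constants it has sat through and, in this reckoning, grows with the equivalents.

| flask | electrophile | nucleophile | remark | time |
|---|---|---|---|---|
| north | 36 mM | 3 equiv | run made earlier |  |
| south-east | 36 mM | 9.2 equiv | run made earlier |  |
| autumn | 36 mM | 2.00 equiv |  | 2.5 min |
| spring | 36 mM | 6.00 equiv |  | 2.5 min |

| run | time / min | electrophile / % | side product / % | target / % | over-reaction product / % | isomer of the product / % |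
|---|---|---|---|---|---|---|
| north | 0.500 | 85.3 | 2.4 | 11.4 | 2.2 | 0.2 |
| north | 1.00 | 72.2 | 7.3 | 16.6 | 3.8 | 3.2 |
| north | 1.50 | 59.2 | 11.2 | 15.4 | 7.2 | 3.7 |
| north | 2.00 | 50.1 | 16.1 | 15.5 | 11.0 | 8.7 |
| north | 2.50 | 42.5 | 19.6 | 16.4 | 10.9 | 10.5 |
| south-east | 0.200 | 82.4 | 0.7 | 13.2 | 2.5 | 0 |
| south-east | 0.417 | 63.8 | 4.4 | 22.5 | 7.4 | 2.1 |
| south-east | 0.667 | 48.1 | 8.1 | 23.8 | 14.7 | 3.2 |
| south-east | 1.33 | 24.9 | 10.2 | 20.8 | 34.5 | 10.2 |
| south-east | 2.50 | 9.3 | 14.0 | 11.2 | 52.4 | 11.0 |

(each reading ± 1 percentage point)

* which of these there is most of at the end, counted by the electrophile in it, autumn (target / electrophile / side product / over-reaction product / isomer of the product)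
* which of these there is most of at the end, counted by the electrophile in it, spring (target / electrophile / side product / over-reaction product / isomer of the product)
* final amount of the leader among these, as a percentage of the electrophile charged, in autumn
* final amount of the leader among these, as a percentage of the electrophile charged, in spring

- percent here means electrophile units held: one side product counts as two

At 36 mM and 2.5 min, the last readings give ln(charge/left) divided by the equivalents: 0.285 in north and 0.258 in south-east. We take their mean, 0.272, the exposure per equivalent.

Now turn the question round. What would have to be true for electrophile to lose the lead in autumn? Amounts count electrophile units, so a rival can pass it only once electrophile has dropped below half of the charge, which needs X above 0.693. Autumn reaches 0.543, short of that, so we reckon it leaves 58.1% and expect electrophile to stay ahead.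

Spring reaches 1.63, well past it, and by our reckoning leaves 19.6%, so the lead is open. South-east, at 1.33 min, had an exposure of 1.39, and there over-reaction product read 34.5%, above electrophile at 24.9% and target at 20.8%. Spring goes further than that, so we expect over-reaction product to lead in spring, near that reading.

The forecast names the same leaders with slightly different amounts, 57% and 32%, the first as “about 57% electrophile left, clearly the leader”.

The flasks give electrophile at 57.0% in autumn and over-reaction product at 33.6% in spring.

    nucleophile + acid set free ⇌ protonated nucleophile, settled at all times (K = 1.00 × 10⁵ L mol⁻¹)
    nucleophile + target → over-reaction product (k = 0.0709 L mol⁻¹ s⁻¹)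
    electrophile + nucleophile → acid set free + target (k = 0.0529 L mol⁻¹ s⁻¹)
    target ⇌ isomer of the product (K = 1.58, k = 0.00587 s⁻¹)
    electrophile + target → side product (k = 0.202 L mol⁻¹ s⁻¹)

In spring, half of the turnover up to 2.5 min of the step from electrophile and nucleophile to target is done by 0.698 min, and half of that of the over-reaction step by 1.22 min, a lag. At 2.5 min in spring the former step uses nucleophile at 0.95 of the over-reaction step's rate.

Take a neighbour flask, spring's recipe at 14 mM of electrophile, with the equivalents and the time held. The nucleophile there is thinner by the same factor as the electrophile, so we reckon the exposure falls to 0.634, below the threshold, leaving 53.0%. The computed neighbour holds 51.4% of electrophile, and its leader is electrophile.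

The numbers in the tables were generated by integration from invented constants; scatter was added.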